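**Plan**

- Cuts: the 14-membered ring is opened at the C12–C13 single bond. Further cuts are C1=C2 (Wittig), C10–C11 (carbocupration of propyne), C8–C9 and C7–CH3 (methylalumination, oxirane opening) and C3'–C4' of the side chain (allyl anion prenylation). C2 and C7 are then reconnected to the cyclohexane ring of limonene-1,2-diol.
- Enabling feature: C12 is the vinylic CH of the 11Z trisubstituted ring olefin, and C13 is an unbranched CH2 separated from the C1=C2 enoate by C14. A (Z)-1-iodoalkene and an ester-tolerant primary alkylzinc therefore map onto these two atoms and can be joined with retention of geometry.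
- Forward order: the isopropenyl group of the protected diol is prenylated, the six-membered ring is cleaved to a C2 aldehyde and a C7 methyl ketone, the C7–C12 arm is grown from the ketone, the C1/C13/C14 unit is added at the aldehyde, and the macrocycle (the only ring of the target) is closed last.
- Stereochemistry: C4 (R) is C4 of (R)-limonene and is never alpha to a carbonyl. 7E comes from syn methylalumination, 11Z from syn carbocupration, 1E from a stabilised ylide; the ring closure carries all of them over unchanged.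

Key step: step 14

Remark: locants follow the target name methyl (1E,4R,7E,11Z)-7,11-dimethyl-4-(6-methylhepta-1,5-dien-2-yl)cyclotetradeca-1,7,11-triene-1-carboxylate; primed locants belong to the side chain (C2' on the ring).

**Route**

Step 1
Reactants: 1 (1S,2S,4R)-limonene-1,2-diol
Product: 2 acetonide of 1
Conditions: Me2C(OMe)2, CSA (cat.), CH2Cl2, rt
Reagents that add atoms: 2,2-dimethoxypropane, COC(C)(C)OC
Why: Acid-catalysed acetonide formation (transketalisation) caps both hydroxyl groups so that the isopropenyl methyl group is the only site open to the coming metalation; no stereocentre is involved.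

Step 2
Reactants: 2 acetonide of 1; 3 prenyl bromide
Product: 5 acetonide of (1S,2S,4R)-1-methyl-4-(6-methylhepta-1,5-dien-2-yl)cyclohexane-1,2-diol, via allyllithium 4 (not isolated)
Conditions: n-BuLi, TMEDA, hexane, rt; then 3, THF, −78 °C to rt
Reagents that add atoms: none
Why: Allylic lithiation of the isopropenyl methyl group and SN2 alkylation of the 2-substituted allyllithium (its two CH2 termini are equivalent) with the primary allylic bromide, a transformation with close precedent on limonene itself, should install the whole side chain and leave C4 untouched.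

Step 3
Reactants: 5 prenylated acetonide
Product: 7 (3R)-3-(6-methylhepta-1,5-dien-2-yl)-6-oxoheptanal, via diol 6 (not isolated)
Conditions: H5IO6, THF/H2O, 0 °C to rt
Reagents that add atoms: none
Why: Acid hydrolysis of the strained trans-fused ketal followed in the same flask by periodate glycol cleavage (Malaprade reaction) should open the ring to the C2 aldehyde and the C7 methyl ketone; the stereocentre is beta to the aldehyde and cannot epimerise.

Step 4
Reactants: 7 keto aldehyde
Product: 8 (5R)-7-hydroxy-5-(6-methylhepta-1,5-dien-2-yl)heptan-2-one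
Conditions: NaBH4 (0.3 equiv), EtOH/CH2Cl2, −78 °C
Reagents that add atoms: none
Why: Chemoselective borohydride reduction of the aldehyde in the presence of the methyl ketone at low temperature stores C2 at the alcohol level for the organometallic steps that follow.

Step 5
Reactants: 8 keto alcohol
Product: 9 (5R)-7-[(tert-butyldimethylsilyl)oxy]-5-(6-methylhepta-1,5-dien-2-yl)heptan-2-one
Conditions: TBSCl, imidazole, DMF, rt
Reagents that add atoms: tert-butyldimethylsilyl chloride, CC(C)(C)[Si](C)(C)Cl
Why: Silylation of the primary alcohol gives an ether that withstands lithium amide, Me3Al and Grignard chemistry, which an acetal at C2 would not.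

Step 6
Reactants: 9 silyl ether ketone
Product: 12 tert-butyldimethyl{[(3R)-3-(6-methylhepta-1,5-dien-2-yl)hept-6-yn-1-yl]oxy}silane, via lithium enolate 10 (not isolated), via enol phosphate 11 (not isolated)
Conditions: LiN(i-Pr)2, THF, −78 °C; ClP(O)(OEt)2, −78 °C to rt; LiN(i-Pr)2 (2.3 equiv), −78 °C to rt; H2O
Reagents that add atoms: none
Why: Kinetic deprotonation at the methyl group, O-phosphorylation and base-induced elimination of the enol phosphate (methyl ketone to terminal alkyne conversion) should give the C7≡C8 alkyne, the ketone methyl carbon becoming C8.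

Step 7
Reactants: 12 terminal alkyne; 13 oxirane
Product: 16 (3E,7R)-9-[(tert-butyldimethylsilyl)oxy]-4-methyl-7-(6-methylhepta-1,5-dien-2-yl)non-3-en-1-ol, via alkenylalane 14 (not isolated), via lithium alanate 15 (not isolated)
Conditions: Me3Al, Cp2ZrCl2 (0.25 equiv), CH2Cl2, rt; evaporation; n-BuLi, hexane, −78 °C; 13, THF, −78 °C to rt
Reagents that add atoms: trimethylaluminium, C[Al](C)C
Why: Zirconium-catalysed syn methylalumination of the terminal alkyne (Negishi carboalumination) places CH3 on C7 and aluminium on C8 cis to each other, and the derived alanate opens oxirane with retention, so the 7E geometry is fixed by the syn addition.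

Step 8
Reactants: 16 homoallylic alcohol
Product: 17 {[(3R,6E)-9-bromo-6-methyl-3-(6-methylhepta-1,5-dien-2-yl)non-6-en-1-yl]oxy}(tert-butyl)dimethylsilane
Conditions: CBr4, PPh3, CH2Cl2, 0 °C
Reagents that add atoms: tetrabromomethane, BrC(Br)(Br)Br
Why: The Appel reaction converts the primary alcohol into the bromide under neutral conditions that leave the silyl ether and the olefins alone.

Step 9
Reactants: 17 homoallylic bromide; 18 propyne
Product: 22 tert-butyl{[(3R,6E,10Z)-11-iodo-6,10-dimethyl-3-(6-methylhepta-1,5-dien-2-yl)undeca-6,10-dien-1-yl]oxy}dimethylsilane, via Grignard reagent 19 (not isolated), via alkylcopper 20 (not isolated), via alkenylcopper 21 (not isolated)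
Conditions: Mg, Et2O, reflux; CuBr·SMe2, Et2O/Me2S, −45 °C; 18, −25 °C; I2, THF, −50 to 0 °C
Reagents that add atoms: iodine, [I][I]
Why: In the Normant carbocupration the alkylcopper adds syn across propyne with copper on the terminal carbon, and iodinolysis with retention should give the (Z)-1-iodo-2-methylalkene with iodine cis to the chain, which fixes the 11Z geometry.

Step 10
Reactants: 22 silyl ether
Product: 23 (3R,6E,10Z)-11-iodo-6,10-dimethyl-3-(6-methylhepta-1,5-dien-2-yl)undeca-6,10-dien-1-ol
Conditions: HF·pyridine, pyridine, THF, 0 °C to rt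
Reagents that add atoms: none
Why: Buffered fluoride desilylation frees the C2 alcohol without affecting the iodoalkene or the acid-sensitive trisubstituted olefins.

Step 11
Reactants: 23 primary alcohol; 24 3-(triphenyl-λ5-phosphanylidene)oxolan-2-one
Product: 26 (3E)-3-[(3R,6E,10Z)-11-iodo-6,10-dimethyl-3-(6-methylhepta-1,5-dien-2-yl)undeca-6,10-dien-1-ylidene]oxolan-2-one, via aldehyde 25 (not isolated)
Conditions: Dess–Martin periodinane, pyridine, CH2Cl2, 0 °C to rt; then 24, 40 °C
Reagents that add atoms: none
Why: Dess–Martin oxidation followed in the same flask by Wittig olefination with the lactone-stabilised ylide should give the (E)-alkylidene lactone, the chain ending up trans to the carbonyl as is usual for stabilised ylides; this fixes the 1E geometry and brings in C1, C13 and C14.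

Step 12
Reactants: 26 alkylidene lactone
Product: 28 methyl (2E,5R,8E,12Z)-2-(2-hydroxyethyl)-13-iodo-8,12-dimethyl-5-(6-methylhepta-1,5-dien-2-yl)trideca-2,8,12-trienoate, via potassium carboxylate 27 (not isolated)
Conditions: KOH (1.05 equiv), THF/H2O, 0 °C to rt; evaporation; MeI, DMF, rt
Reagents that add atoms: potassium hydroxide, [K+].[OH-]; iodomethane, CI
Why: Saponification of the lactone and irreversible SN2 methylation of the carboxylate salt pull the ring–chain equilibrium to the open form and unveil the methyl ester and the C13 hydroxyl without touching the olefin geometry.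

Step 13
Reactants: 28 hydroxy ester
Product: 29 methyl (2E,5R,8E,12Z)-13-iodo-2-(2-iodoethyl)-8,12-dimethyl-5-(6-methylhepta-1,5-dien-2-yl)trideca-2,8,12-trienoate
Conditions: I2, PPh3, imidazole, CH2Cl2, 0 °C
Reagents that add atoms: iodine, [I][I]
Why: Appel-type iodination (Garegg–Samuelsson conditions) turns the primary alcohol into the iodide under near-neutral conditions, fast enough to outrun relactonisation.

Step 14
Reactants: 29 iodoalkyl (Z)-iodoalkene
Product: 31 methyl (1E,4R,7E,11Z)-7,11-dimethyl-4-(6-methylhepta-1,5-dien-2-yl)cyclotetradeca-1,7,11-triene-1-carboxylate, via alkylzinc iodide 30 (not isolated)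
Conditions: Zn (activated with BrCH2CH2Br, TMSCl), THF, 35 °C; then slow addition to PdCl2(dppf) (10 mol %), THF/DMA, 60 °C (final 2 mM)
Reagents that add atoms: none
Why: Zinc inserts oxidatively into the primary carbon–iodine bond of 29 while the alkenyl iodide and the ester stay untouched, giving 30; zerovalent palladium then adds into the (Z)-alkenyl iodide with retention, the tethered alkylzinc transmetalates to divalent palladium, and reductive elimination forms the C12–C13 C(sp3)–C(sp2) bond. The closest known reaction type is the Negishi coupling of primary alkylzinc halides with alkenyl iodides, used here in the ring-closing sense familiar from B-alkyl Suzuki–Miyaura macrocyclisations. The 14-membered carbocycle closes end to end: transmetalation gives a 15-membered palladacycle and reductive elimination contracts it to the ring, which should be helped by the two cis-in-ring olefins (C1=C2 and C11=C12) turning the chain ends toward each other. No stereocentre is formed; the 11Z geometry is carried over with retention from the iodoalkene, and the 1E and 7E olefins and C4 (R) are spectators. The step needs chemoselective zinc insertion (secured by the far higher reactivity of the primary alkyl iodide in THF without salt additives), intramolecular over intermolecular coupling (slow addition to the catalyst at high dilution), and reductive elimination over beta-hydride elimination (wide-bite-angle dppf ligand).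

**Compound list**

1 | (1S,2S,4R)-1-methyl-4-(prop-1-en-2-yl)cyclohexane-1,2-diol [(1S,2S,4R)-limonene-1,2-diol] | C[C@]1(O)CC[C@H](C[C@@H]1O)C(C)=C | starting material
2 | acetonide of 1 (2,2-dimethyl-1,3-dioxolane across O1 and O2) | C[C@]12CC[C@H](C[C@@H]1OC(C)(C)O2)C(C)=C | intermediate
3 | 1-bromo-3-methylbut-2-ene (prenyl bromide) | CC(C)=CCBr | starting material
4 | allyllithium of 2 (lithium on the former isopropenyl methyl carbon; formed in situ) | C[C@]12CC[C@H](C[C@@H]1OC(C)(C)O2)C(=C)C[Li] | intermediate
5 | acetonide of (1S,2S,4R)-1-methyl-4-(6-methylhepta-1,5-dien-2-yl)cyclohexane-1,2-diol | C[C@]12CC[C@H](C[C@@H]1OC(C)(C)O2)C(=C)CCC=C(C)C | intermediate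
6 | (1S,2S,4R)-1-methyl-4-(6-methylhepta-1,5-dien-2-yl)cyclohexane-1,2-diol (formed in situ) | C[C@]1(O)CC[C@H](C[C@@H]1O)C(=C)CCC=C(C)C | intermediate
7 | (3R)-3-(6-methylhepta-1,5-dien-2-yl)-6-oxoheptanal | C=C(CCC=C(C)C)[C@H](CCC(C)=O)CC=O | intermediate
8 | (5R)-7-hydroxy-5-(6-methylhepta-1,5-dien-2-yl)heptan-2-one | C=C(CCC=C(C)C)[C@H](CCC(C)=O)CCO | intermediate
9 | (5R)-7-[(tert-butyldimethylsilyl)oxy]-5-(6-methylhepta-1,5-dien-2-yl)heptan-2-one | C=C(CCC=C(C)C)[C@H](CCC(C)=O)CCO[Si](C)(C)C(C)(C)C | intermediate
10 | terminal lithium enolate of 9 (formed in situ) | C=C(CCC=C(C)C)[C@H](CCC(=C)O[Li])CCO[Si](C)(C)C(C)(C)C | intermediate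
11 | (5R)-7-[(tert-butyldimethylsilyl)oxy]-5-(6-methylhepta-1,5-dien-2-yl)hept-1-en-2-yl diethyl phosphate (formed in situ) | C=C(CCC=C(C)C)[C@H](CCC(=C)OP(=O)(OCC)OCC)CCO[Si](C)(C)C(C)(C)C | intermediate
12 | tert-butyldimethyl{[(3R)-3-(6-methylhepta-1,5-dien-2-yl)hept-6-yn-1-yl]oxy}silane | C=C(CCC=C(C)C)[C@H](CCC#C)CCO[Si](C)(C)C(C)(C)C | intermediate
13 | oxirane | C1CO1 | starting material
14 | [(1E,5R)-7-[(tert-butyldimethylsilyl)oxy]-2-methyl-5-(6-methylhepta-1,5-dien-2-yl)hept-1-en-1-yl]dimethylalane (formed in situ) | C=C(CCC=C(C)C)[C@H](CC/C(C)=C/[Al](C)C)CCO[Si](C)(C)C(C)(C)C | intermediate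
15 | lithium butyl(dimethyl)alanate of 14 (formed in situ) | C=C(CCC=C(C)C)[C@H](CC/C(C)=C/[Al-](C)(C)CCCC)CCO[Si](C)(C)C(C)(C)C.[Li+] | intermediate
16 | (3E,7R)-9-[(tert-butyldimethylsilyl)oxy]-4-methyl-7-(6-methylhepta-1,5-dien-2-yl)non-3-en-1-ol | C=C(CCC=C(C)C)[C@H](CC/C(C)=C/CCO)CCO[Si](C)(C)C(C)(C)C | intermediate
17 | {[(3R,6E)-9-bromo-6-methyl-3-(6-methylhepta-1,5-dien-2-yl)non-6-en-1-yl]oxy}(tert-butyl)dimethylsilane | C=C(CCC=C(C)C)[C@H](CC/C(C)=C/CCBr)CCO[Si](C)(C)C(C)(C)C | intermediate
18 | propyne | CC#C | starting material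
19 | Grignard reagent of 17 (MgBr in place of Br; formed in situ) | C=C(CCC=C(C)C)[C@H](CC/C(C)=C/CC[Mg]Br)CCO[Si](C)(C)C(C)(C)C | intermediate
20 | alkylcopper from 19 (formed in situ) | C=C(CCC=C(C)C)[C@H](CC/C(C)=C/CC[Cu])CCO[Si](C)(C)C(C)(C)C | intermediate
21 | (Z)-alkenylcopper from 20 and propyne (copper cis to the chain; formed in situ) | C=C(CCC=C(C)C)[C@H](CC/C(C)=C/CC/C(C)=C\[Cu])CCO[Si](C)(C)C(C)(C)C | intermediate
22 | tert-butyl{[(3R,6E,10Z)-11-iodo-6,10-dimethyl-3-(6-methylhepta-1,5-dien-2-yl)undeca-6,10-dien-1-yl]oxy}dimethylsilane | C=C(CCC=C(C)C)[C@H](CC/C(C)=C/CC/C(C)=C\I)CCO[Si](C)(C)C(C)(C)C | intermediate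
23 | (3R,6E,10Z)-11-iodo-6,10-dimethyl-3-(6-methylhepta-1,5-dien-2-yl)undeca-6,10-dien-1-ol | C=C(CCC=C(C)C)[C@H](CC/C(C)=C/CC/C(C)=C\I)CCO | intermediate
24 | 3-(triphenyl-λ5-phosphanylidene)oxolan-2-one | O=C1OCCC1=P(c1ccccc1)(c1ccccc1)c1ccccc1 | starting material
25 | (3R,6E,10Z)-11-iodo-6,10-dimethyl-3-(6-methylhepta-1,5-dien-2-yl)undeca-6,10-dienal (formed in situ) | C=C(CCC=C(C)C)[C@H](CC/C(C)=C/CC/C(C)=C\I)CC=O | intermediate
26 | (3E)-3-[(3R,6E,10Z)-11-iodo-6,10-dimethyl-3-(6-methylhepta-1,5-dien-2-yl)undeca-6,10-dien-1-ylidene]oxolan-2-one | C=C(CCC=C(C)C)[C@H](CC/C(C)=C/CC/C(C)=C\I)C/C=C1/C(=O)OCC1 | intermediate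
27 | potassium (2E,5R,8E,12Z)-2-(2-hydroxyethyl)-13-iodo-8,12-dimethyl-5-(6-methylhepta-1,5-dien-2-yl)trideca-2,8,12-trienoate (formed in situ) | C=C(CCC=C(C)C)[C@H](CC/C(C)=C/CC/C(C)=C\I)C/C=C(/C(=O)[O-])CCO.[K+] | intermediate
28 | methyl (2E,5R,8E,12Z)-2-(2-hydroxyethyl)-13-iodo-8,12-dimethyl-5-(6-methylhepta-1,5-dien-2-yl)trideca-2,8,12-trienoate | C=C(CCC=C(C)C)[C@H](CC/C(C)=C/CC/C(C)=C\I)C/C=C(/C(=O)OC)CCO | intermediate
29 | methyl (2E,5R,8E,12Z)-13-iodo-2-(2-iodoethyl)-8,12-dimethyl-5-(6-methylhepta-1,5-dien-2-yl)trideca-2,8,12-trienoate | C=C(CCC=C(C)C)[C@H](CC/C(C)=C/CC/C(C)=C\I)C/C=C(/C(=O)OC)CCI | intermediate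
30 | alkylzinc iodide of 29 (ZnI in place of the primary iodine; formed in situ) | C=C(CCC=C(C)C)[C@H](CC/C(C)=C/CC/C(C)=C\I)C/C=C(/C(=O)OC)CC[Zn]I | intermediate
31 | methyl (1E,4R,7E,11Z)-7,11-dimethyl-4-(6-methylhepta-1,5-dien-2-yl)cyclotetradeca-1,7,11-triene-1-carboxylate | C=C(CCC=C(C)C)[C@H]1C/C=C(/C(=O)OC)CC/C=C(/C)CC/C=C(\C)CC1 | target

**Step count and risks**

Total step count: 14. Longest linear sequence: 14 steps (1 to 31).

Steps most likely to fail:

Step 14. Zinc may also insert into the alkenyl iodide, the alkylzinc may be protonated before it reaches the catalyst, chains may couple with one another instead of closing, and the alkylpalladium intermediate may lose a beta-hydride. The fallback changes the organometallic partner from zinc to boron and sets out from 29. Light-driven radical borylation of the primary iodide (B2cat2, DMF, blue light) would give the catechol boronate F1, which is transesterified in the same flask (pinacol, Et3N) to the pinacol boronate F2. An intramolecular B-alkyl Suzuki–Miyaura coupling (PdCl2(dppf), Cs2CO3, DMF/THF/H2O, slow addition) would then close the same C12–C13 bond and return to the route at 31.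

Step 2. Metalation may be incomplete or unselective, the base may attack the ketal, and alkylation may take place through the tertiary end of the prenyl unit. The fallback builds the side chain on the neutral alkene and sets out from 2. A Lewis-acid-promoted carbonyl-ene reaction with formaldehyde ((CH2O)n, Me2AlCl, CH2Cl2, −78 to 0 °C) would give the homoallylic alcohol F3, and an Appel-type iodination (I2, PPh3, imidazole) the primary iodide F4. Copper-catalysed coupling with (2-methylprop-1-en-1-yl)magnesium bromide (CuI cat., THF, −20 °C) would then deliver 5, where the route is rejoined.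

Step 12. The γ-hydroxy ester may close back to the lactone during methylation, isolation or the following iodination, and hydroxide may add to the alkylidene lactone in conjugate fashion. The fallback never forms a free γ-hydroxy ester and sets out from 23. The same oxidation to 25 is followed by Wittig olefination with the acyclic ylide methyl 4-[(tert-butyldimethylsilyl)oxy]-2-(triphenyl-λ5-phosphanylidene)butanoate F5, prepared from methyl (triphenylphosphoranylidene)acetate and tert-butyl(2-iodoethoxy)dimethylsilane, to give the silyl ether enoate F6. Ph3PBr2 (CH2Cl2, rt) would convert the silyl ether directly into the bromide F7, and halide exchange (NaI, acetone) returns to the route at 29.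

Further compounds
F1 | step 14 | methyl (2E,5R,8E,12Z)-2-[2-(1,3,2-benzodioxaborol-2-yl)ethyl]-13-iodo-8,12-dimethyl-5-(6-methylhepta-1,5-dien-2-yl)trideca-2,8,12-trienoate | C=C(CCC=C(C)C)[C@H](CC/C(C)=C/CC/C(C)=C\I)C/C=C(/C(=O)OC)CCB1Oc2ccccc2O1
F2 | step 14 | methyl (2E,5R,8E,12Z)-13-iodo-8,12-dimethyl-5-(6-methylhepta-1,5-dien-2-yl)-2-[2-(4,4,5,5-tetramethyl-1,3,2-dioxaborolan-2-yl)ethyl]trideca-2,8,12-trienoate | C=C(CCC=C(C)C)[C@H](CC/C(C)=C/CC/C(C)=C\I)C/C=C(/C(=O)OC)CCB1OC(C)(C)C(C)(C)O1
F3 | step 2 | acetonide of (1S,2S,4R)-4-(4-hydroxybut-1-en-2-yl)-1-methylcyclohexane-1,2-diol | C[C@]12CC[C@H](C[C@@H]1OC(C)(C)O2)C(=C)CCO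
F4 | step 2 | acetonide of (1S,2S,4R)-4-(4-iodobut-1-en-2-yl)-1-methylcyclohexane-1,2-diol | C[C@]12CC[C@H](C[C@@H]1OC(C)(C)O2)C(=C)CCI
F5 | step 12 | methyl 4-[(tert-butyldimethylsilyl)oxy]-2-(triphenyl-λ5-phosphanylidene)butanoate | COC(=O)C(CCO[Si](C)(C)C(C)(C)C)=P(c1ccccc1)(c1ccccc1)c1ccccc1
F6 | step 12 | methyl (2E,5R,8E,12Z)-2-{2-[(tert-butyldimethylsilyl)oxy]ethyl}-13-iodo-8,12-dimethyl-5-(6-methylhepta-1,5-dien-2-yl)trideca-2,8,12-trienoate | C=C(CCC=C(C)C)[C@H](CC/C(C)=C/CC/C(C)=C\I)C/C=C(/C(=O)OC)CCO[Si](C)(C)C(C)(C)C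
F7 | step 12 | methyl (2E,5R,8E,12Z)-2-(2-bromoethyl)-13-iodo-8,12-dimethyl-5-(6-methylhepta-1,5-dien-2-yl)trideca-2,8,12-trienoate | C=C(CCC=C(C)C)[C@H](CC/C(C)=C/CC/C(C)=C\I)C/C=C(/C(=O)OC)CCBr
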